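The C3–C4 bond of the pyranone (ring C) is the one disconnection. In the target, O1–C2=C3–OMe is a doubly oxygenated alkene in which C3 is the electron-rich end of the O1 enol ether, and the C4 carbonyl sits on C4a of ring A, ortho to the O1-bearing C8a. The precursor is therefore racemic acid 12: a ring-A salicylic acid whose phenolic oxygen carries the ring-B benzylic carbon (future C2) and, next to it, a dimethyl acetal (future C3 and its OMe). One treatment with trifluoroacetic anhydride should unveil the methoxyvinyl ether, acylate it at C3 and so close ring C with every oxygen already in place. Both arenes come from vanillin.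

Key step: step 9

Remark on the chemistry: the target has no stereocentre, so there is no enantiomer to select; the only stereocentre of the route (the benzylic carbon of 10–13) is carried as the racemate and is erased in step 9. 2,2-Dimethoxyacetaldehyde is sold as an aqueous solution and is dried before use.

Step 1
Reactants: 1 vanillin
Product: 2 4-(benzyloxy)-3-methoxybenzaldehyde
Conditions: BnBr, K2CO3, DMF, rt
Reagents that add atoms: benzyl bromide, BrCc1ccccc1
Why: Williamson etherification of the only acidic OH, the phenoxide displacing bromide from benzyl bromide.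

Step 2
Reactants: 2 4-(benzyloxy)-3-methoxybenzaldehyde
Product: 4 4-(benzyloxy)-3-methoxyphenol, via 4-(benzyloxy)-3-methoxyphenyl formate 3 (not isolated)
Conditions: mCPBA, CH2Cl2, 0 °C → rt; aq NaHCO3 wash; then K2CO3 (cat.), MeOH, rt
Reagents that add atoms: meta-chloroperoxybenzoic acid, O=C(OO)c1cccc(Cl)c1
Why: Baeyer–Villiger (Dakin-type) oxidation in which the para-alkoxy aryl group migrates in preference to hydride, followed by base-catalysed methanolysis of the aryl formate; benzyl and methyl ethers are inert.

Step 3
Reactants: 4 4-(benzyloxy)-3-methoxyphenol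
Product: 5 5-(benzyloxy)-2-hydroxy-4-methoxybenzaldehyde
Conditions: MgCl2, Et3N, (CH2O)n, MeCN, reflux; aq HCl work-up
Reagents that add atoms: paraformaldehyde (as formaldehyde), C=O
Why: Magnesium phenoxide-directed ortho-formylation (Casnati–Skattebøl), which should go to the open ortho carbon para to the methoxy group and not to the carbon wedged between OH and OMe.

Step 4
Reactants: 4 4-(benzyloxy)-3-methoxyphenol
Product: 6 1-(benzyloxy)-2,4-dimethoxybenzene
Conditions: MeI, K2CO3, acetone, reflux
Reagents that add atoms: iodomethane, CI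
Why: Williamson O-methylation of the phenol, which turns the same vanillin-derived phenol into the ring-B oxygenation pattern.

Step 5
Reactants: 6 1-(benzyloxy)-2,4-dimethoxybenzene
Product: 7 1-(benzyloxy)-5-bromo-2,4-dimethoxybenzene
Conditions: NBS, MeCN, 0 °C → rt
Reagents that add atoms: N-bromosuccinimide, O=C1CCC(=O)N1Br
Why: Electrophilic aromatic bromination at C5, which is para to one methoxy group and ortho to the other, whereas C3 is flanked by two substituents and C6 is activated only by the benzyloxy group.

Step 6
Reactants: 7 1-(benzyloxy)-5-bromo-2,4-dimethoxybenzene; 8 2,2-dimethoxyacetaldehyde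
Product: 10 rac-1-[5-(benzyloxy)-2,4-dimethoxyphenyl]-2,2-dimethoxyethan-1-ol, via [5-(benzyloxy)-2,4-dimethoxyphenyl]lithium 9 (not isolated)
Conditions: n-BuLi, THF, −78 °C; then anhydrous 8, −78 → 0 °C; aq NH4Cl
Reagents that add atoms: none
Why: Bromine–lithium exchange is faster at −78 °C than any deprotonation, and the ortho-methoxy-stabilised aryllithium adds 1,2 to the aldehyde; the new carbinol stereocentre forms without control as the racemate, which is acceptable because step 9 makes this carbon the sp2 C2.

Step 7
Reactants: 5 5-(benzyloxy)-2-hydroxy-4-methoxybenzaldehyde; 10 rac-1-[5-(benzyloxy)-2,4-dimethoxyphenyl]-2,2-dimethoxyethan-1-ol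
Product: 11 rac-5-(benzyloxy)-2-{1-[5-(benzyloxy)-2,4-dimethoxyphenyl]-2,2-dimethoxyethoxy}-4-methoxybenzaldehyde
Conditions: PPh3, DIAD, THF, 0 °C → rt
Reagents that add atoms: none
Why: Mitsunobu etherification, in which the acidic salicylaldehyde OH protonates the betaine and its phenoxide displaces the oxyphosphonium group of the benzylic carbinol with inversion (immaterial for a racemate), while aldehyde, acetal and benzyl ethers stay untouched.

Step 8
Reactants: 11 rac-5-(benzyloxy)-2-{1-[5-(benzyloxy)-2,4-dimethoxyphenyl]-2,2-dimethoxyethoxy}-4-methoxybenzaldehyde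
Product: 12 rac-5-(benzyloxy)-2-{1-[5-(benzyloxy)-2,4-dimethoxyphenyl]-2,2-dimethoxyethoxy}-4-methoxybenzoic acid
Conditions: NaClO2, NaH2PO4, 2-methylbut-2-ene, t-BuOH/THF/H2O, rt
Reagents that add atoms: sodium chlorite, [Na+].[O-]Cl=O
Why: Pinnick oxidation of the aryl aldehyde at about pH 4, mild enough for the α-aryloxy dimethyl acetal and the benzyl ethers, with the alkene removing hypochlorous acid before it can chlorinate the electron-rich rings.

Step 9
Reactants: 12 rac-5-(benzyloxy)-2-{1-[5-(benzyloxy)-2,4-dimethoxyphenyl]-2,2-dimethoxyethoxy}-4-methoxybenzoic acid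
Product: 15 6,5'-bis(benzyloxy)-3,7,2',4'-tetramethoxyflavone, via mixed trifluoroacetic anhydride 13 (not isolated), via methoxyvinyl ether anhydride 14 (not isolated)
Conditions: (CF3CO)2O (2.5 equiv), CH2Cl2 (0.02 M), 0 °C → rt
Reagents that add atoms: none
Why: Proposed new method: trifluoroacetic anhydride first converts the acid into the mixed aroyl trifluoroacetic anhydride 13 and then, by O-acylation of an acetal methoxy group or through the trifluoroacetic acid released, ionises the acetal to a methoxy oxocarbenium ion that sheds the benzylic C2–H to give the 2-methoxyvinyl aryl ether 14 (methanol leaves as methyl trifluoroacetate); C3 of 14, the β-carbon of the O1 enol ether, then attacks the activated aroyl carbon, and the C2 cation so formed, stabilised by O1 and by the 2,4-dimethoxyaryl ring, loses the C3 proton to give the 3-methoxy-4-pyranone. The closest known reactions are the β-acylation of enol ethers and of acetals by trifluoroacetic anhydride or reactive acid chlorides and the Friedel–Crafts-type closure of 3-aryloxyacrylic acids to chromones; intramolecular delivery of an aroyl group to an acetal-derived enol ether has no direct precedent. Ring C closes 6-endo-trig on the enol ether through a six-membered transition state, and only the C3–C4 bond is made. No stereocentre is formed: the benzylic stereocentre of 12 becomes sp2 C2, and both geometries of 14 can close because the same C3 π-lobe attacks in either. The step needs acylation at C3 instead of at C2 (a five-membered closure over the in-plane O1 tether that would create a quaternary carbon), at the ring-B C6'–H (seven-membered ring) or by the reagent itself (trifluoroacetylation), and it needs the oxocarbenium ion to lose a proton faster than it alkylates the ring-A C–H next to O1 or the benzylic C–O1 bond ionises. Tether length and the doubly stabilised C2 cation should secure the first set, while high dilution, a small excess of anhydride and the low acidity of the medium (only the trifluoroacetic acid that the reaction releases) are meant to secure the rest.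

Step 10
Reactants: 15 6,5'-bis(benzyloxy)-3,7,2',4'-tetramethoxyflavone
Product: 16 6,5'-dihydroxy-3,7,2',4'-tetramethoxyflavone
Conditions: H2 (1 atm), 10% Pd/C, EtOAc–MeOH, rt
Reagents that add atoms: none
Why: Catalytic hydrogenolysis cleaves both aryl benzyl ethers under conditions that leave the chromone C2=C3 bond, the carbonyl and the four methyl ethers alone.

Compound list
1 | vanillin (4-hydroxy-3-methoxybenzaldehyde) | COc1cc(C=O)ccc1O | starting material
2 | 4-(benzyloxy)-3-methoxybenzaldehyde | COc1cc(C=O)ccc1OCc1ccccc1 | intermediate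
3 | 4-(benzyloxy)-3-methoxyphenyl formate (formed in the flask, not isolated) | COc1cc(OC=O)ccc1OCc1ccccc1 | intermediate
4 | 4-(benzyloxy)-3-methoxyphenol | COc1cc(O)ccc1OCc1ccccc1 | intermediate
5 | 5-(benzyloxy)-2-hydroxy-4-methoxybenzaldehyde | COc1cc(O)c(C=O)cc1OCc1ccccc1 | intermediate
6 | 1-(benzyloxy)-2,4-dimethoxybenzene | COc1ccc(OCc2ccccc2)c(OC)c1 | intermediate
7 | 1-(benzyloxy)-5-bromo-2,4-dimethoxybenzene | COc1cc(OC)c(OCc2ccccc2)cc1Br | intermediate
8 | 2,2-dimethoxyacetaldehyde | COC(OC)C=O | starting material
9 | [5-(benzyloxy)-2,4-dimethoxyphenyl]lithium (formed in the flask, not isolated) | [Li]c1cc(OCc2ccccc2)c(OC)cc1OC | intermediate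
10 | rac-1-[5-(benzyloxy)-2,4-dimethoxyphenyl]-2,2-dimethoxyethan-1-ol (racemate) | COC(OC)C(O)c1cc(OCc2ccccc2)c(OC)cc1OC | intermediate
11 | rac-5-(benzyloxy)-2-{1-[5-(benzyloxy)-2,4-dimethoxyphenyl]-2,2-dimethoxyethoxy}-4-methoxybenzaldehyde (racemate) | COC(OC)C(Oc1cc(OC)c(OCc2ccccc2)cc1C=O)c1cc(OCc2ccccc2)c(OC)cc1OC | intermediate
12 | rac-5-(benzyloxy)-2-{1-[5-(benzyloxy)-2,4-dimethoxyphenyl]-2,2-dimethoxyethoxy}-4-methoxybenzoic acid (racemate) | COC(OC)C(Oc1cc(OC)c(OCc2ccccc2)cc1C(=O)O)c1cc(OCc2ccccc2)c(OC)cc1OC | intermediate
13 | rac-5-(benzyloxy)-2-{1-[5-(benzyloxy)-2,4-dimethoxyphenyl]-2,2-dimethoxyethoxy}-4-methoxybenzoic trifluoroacetic anhydride (racemate; formed in the flask, not isolated) | COC(OC)C(Oc1cc(OC)c(OCc2ccccc2)cc1C(=O)OC(=O)C(F)(F)F)c1cc(OCc2ccccc2)c(OC)cc1OC | intermediate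
14 | 5-(benzyloxy)-2-{1-[5-(benzyloxy)-2,4-dimethoxyphenyl]-2-methoxyethenyloxy}-4-methoxybenzoic trifluoroacetic anhydride (E/Z mixture, geometry not defined; formed in the flask, not isolated) | COC=C(Oc1cc(OC)c(OCc2ccccc2)cc1C(=O)OC(=O)C(F)(F)F)c1cc(OCc2ccccc2)c(OC)cc1OC | intermediate
15 | 6,5'-bis(benzyloxy)-3,7,2',4'-tetramethoxyflavone (6-(benzyloxy)-2-[5-(benzyloxy)-2,4-dimethoxyphenyl]-3,7-dimethoxy-4H-chromen-4-one) | COc1cc(OC)c(-c2oc3cc(OC)c(OCc4ccccc4)cc3c(=O)c2OC)cc1OCc1ccccc1 | intermediate
16 | 6,5'-dihydroxy-3,7,2',4'-tetramethoxyflavone (6-hydroxy-2-(5-hydroxy-2,4-dimethoxyphenyl)-3,7-dimethoxy-4H-chromen-4-one; achiral) | COc1cc(OC)c(-c2oc3cc(OC)c(O)cc3c(=O)c2OC)cc1O | target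

Total step count: 10. Longest linear sequence: 9 (steps 1, 2, 4, 5, 6, 7, 8, 9, 10); step 3 is the side branch that turns phenol 4 into the ring-A partner 5.

Steps most likely to fail

1. Step 9 (Proposed new method). The unveiled enol ether may be intercepted before it cyclises: trifluoroacetylation at C3 by the reagent, alkylation of ring A by the oxocarbenium ion, or acid-induced ionisation of the doubly activated benzylic C–O1 bond. The fallback is the classical flavonol route, all known chemistry, setting out from 5 and returning at 15. One portion of 5 is O-methylated (MeI, K2CO3, acetone) to 5-(benzyloxy)-2,4-dimethoxybenzaldehyde F1. A second portion is treated with excess MeMgBr in THF to give rac-4-(benzyloxy)-2-(1-hydroxyethyl)-5-methoxyphenol F2, which MnO2 in CH2Cl2 should oxidise to 1-[5-(benzyloxy)-2-hydroxy-4-methoxyphenyl]ethan-1-one F3. Claisen–Schmidt condensation of F3 with F1 (KOH, EtOH) should give (E)-3-[5-(benzyloxy)-2,4-dimethoxyphenyl]-1-[5-(benzyloxy)-2-hydroxy-4-methoxyphenyl]prop-2-en-1-one F4. Algar–Flynn–Oyamada oxidation (H2O2, NaOH, MeOH) should convert F4 into 6,5'-bis(benzyloxy)-3-hydroxy-7,2',4'-trimethoxyflavone F5; ring A has no substituent next to the carbonyl, so flavonol and not aurone formation is expected. Methylation of the 3-OH (MeI, K2CO3, acetone) then gives 15.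

2. Step 7. Displacement at the crowded, easily ionised benzylic carbinol may be slow, so that the oxyphosphonium ion is consumed by elimination or by the hydrazide while the hydrogen-bonded salicylaldehyde remains unreacted. The fallback forms the other C–O bond, the aryl–oxygen bond, with the alcohol as nucleophile; it sets out from 10 and returns at 11. Commercial 2-bromo-5-hydroxy-4-methoxybenzaldehyde is benzylated (BnBr, K2CO3, DMF) to 5-(benzyloxy)-2-bromo-4-methoxybenzaldehyde F6. Carbinol 10 is then O-arylated with F6 by palladium-catalysed etherification of a secondary alcohol (t-BuBrettPhos or RockPhos palladium precatalyst, Cs2CO3, toluene, 90 °C), the ortho-formyl group assisting oxidative addition, to give 11.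

3. Step 6. Residual water, hydrate or oligomer in the dried aldehyde may protonate the aryllithium and return debrominated arene instead of the carbinol. The fallback replaces addition to the aldehyde by acylation and reduction; it sets out from 7 and returns at 10. Aryllithium 9, made from 7 as before, is added inversely at −78 °C to methyl 2,2-dimethoxyacetate, an anhydrous distillable ester whose chelated tetrahedral adduct resists over-addition, to give 1-[5-(benzyloxy)-2,4-dimethoxyphenyl]-2,2-dimethoxyethan-1-one F7. NaBH4 in MeOH at 0 °C then reduces F7 to racemic 10.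

Further compounds
F1 | step 9 | 5-(benzyloxy)-2,4-dimethoxybenzaldehyde | COc1cc(OC)c(C=O)cc1OCc1ccccc1
F2 | step 9 | rac-4-(benzyloxy)-2-(1-hydroxyethyl)-5-methoxyphenol | COc1cc(O)c(C(C)O)cc1OCc1ccccc1
F3 | step 9 | 1-[5-(benzyloxy)-2-hydroxy-4-methoxyphenyl]ethan-1-one | COc1cc(O)c(C(C)=O)cc1OCc1ccccc1
F4 | step 9 | (E)-3-[5-(benzyloxy)-2,4-dimethoxyphenyl]-1-[5-(benzyloxy)-2-hydroxy-4-methoxyphenyl]prop-2-en-1-one | COc1cc(OC)c(/C=C/C(=O)c2cc(OCc3ccccc3)c(OC)cc2O)cc1OCc1ccccc1
F5 | step 9 | 6,5'-bis(benzyloxy)-3-hydroxy-7,2',4'-trimethoxyflavone | COc1cc(OC)c(-c2oc3cc(OC)c(OCc4ccccc4)cc3c(=O)c2O)cc1OCc1ccccc1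
F6 | step 7 | 5-(benzyloxy)-2-bromo-4-methoxybenzaldehyde | COc1cc(Br)c(C=O)cc1OCc1ccccc1
F7 | step 6 | 1-[5-(benzyloxy)-2,4-dimethoxyphenyl]-2,2-dimethoxyethan-1-one | COC(OC)C(=O)c1cc(OCc2ccccc2)c(OC)cc1OC
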